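**Plan**

1. The retrosynthesis first cuts, in the tetramethylcyclohexenedione ring, the bond between the enone carbonyl carbon (the C=O next to the alkene carbon that carries the CH(isobutyl) group) and the CMe2 carbon lying between the two carbonyls. That acyl carbon is re-joined to the oxygen of the neighbouring ring ketone, giving an isomeric six-membered enol lactone with an exocyclic isopropylidene group.
2. It then cuts O–C8 and CH(isobutyl)–CH2 of the spiro dihydropyran (retro hetero-Diels–Alder, retro-Knoevenagel) to a caryophylladienol, isovaleraldehyde and a pyran-2,4-dione. The dienol goes back to (−)-caryophyllene oxide, the pyrandione to tetramethylcyclobutane-1,3-dione and tert-butyl acetate.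
3. Forward: the cyclobutane and nine-membered ring are bought, the lactone ring is made by enol lactonization, the dihydropyran ring closes in the cycloaddition, and the carbocycle closes last by a photochemical 1,3-acyl shift. No protecting groups are used.
4. Enabling feature: in the lactone the acyl carbon and the isopropylidene carbon sit 1,3 to each other across the ring oxygen. Both carbons flanking the masked ketone are fully substituted (one ring CMe2, one =CMe2), so nothing can enolize and the only carbon open to the acyl group is the one that becomes the second CMe2 of the trione ring.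
5. Stereochemistry: C1, C9 and C5 come from caryophyllene oxide (C5–O bond kept); the 3Z alkene from the syn-elimination that opens the epoxide; C8 and the isobutyl-bearing carbon from the face- and endo-selective cycloaddition.

Key step: step 5

Assumption: the terpene part is numbered as in caryophyllane (C1/C9 ring fusion, C4 the methyl-bearing alkene carbon, C5 the carbinol carbon, C8 the spiro carbon, C13 its former exocyclic methylene). Dione 9 is drawn as the diketo tautomer although it should exist largely as its 4-hydroxy enol. The cycloaddition is assumed to follow the outer-face mode usual for caryophyllene-type exocyclic methylenes.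

**Step 1**
Reactants: 1 (−)-caryophyllene oxide, (1R,4R,5R,9S)-4,5-epoxycaryophyll-8(13)-ene
Product: 2 (1R,3Z,5R,9S)-caryophylla-3,8(13)-dien-5-ol
Conditions: Et2AlCl, lithium 2,2,6,6-tetramethylpiperidide (premixed, 4 equiv each), toluene, 0 °C; then aqueous KNaC4H4O6
Reagents that add atoms: none
Why: In this regioselective epoxide-to-allylic-alcohol isomerization with a dialkylaluminium amide, the bulky amide bound to the epoxide oxygen should remove, by syn-elimination, a proton from ring methylene C3 (cis to the epoxide hydrogen) rather than from the methyl group (cis to C6), so the C5–O bond and its (R) configuration are kept, the cis (Z) C3=C4 bond that a nine-membered ring accommodates is formed, and C1/C9 are untouched.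

**Step 2**
Reactants: 3 2,2,4,4-tetramethylcyclobutane-1,3-dione; 4 tert-butyl acetate
Product: 7 tert-butyl 4,4,6-trimethyl-3,5-dioxoheptanoate, via lithium enolate of tert-butyl acetate 5 (not isolated), via lithium cyclobutanone aldolate 6 (not isolated)
Conditions: 4, LiN(iPr)2 (1.2 equiv), THF, −78 °C; then 3, −78 → 0 °C; then 1 M HCl, 0 °C
Reagents that add atoms: none
Why: Aldol-type addition of the ester enolate to the strained, non-enolizable cyclobutanedione carbonyl should be followed by strain-driven retro-Claisen ring opening (Claisen-type acyl transfer to a carbon nucleophile, a known mode of cleavage of this diketone), and proton transfer to the stabilized beta-keto ester enolate shields the product from further attack; no stereocentre is formed.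

**Step 3**
Reactants: 7 tert-butyl 4,4,6-trimethyl-3,5-dioxoheptanoate
Product: 9 5,5-dimethyl-6-(propan-2-ylidene)oxane-2,4-dione, via 4,4,6-trimethyl-3,5-dioxoheptanoic acid 8 (not isolated)
Conditions: CF3CO2H, (CF3CO)2O, CH2Cl2, 0 → 23 °C
Reagents that add atoms: none
Why: Acidolysis of the tert-butyl ester and activation of acid 8 as its mixed trifluoroacetic anhydride should let the 5-keto oxygen close the six-membered ring (enol lactonization of a delta-keto acid, as in the CF3CO2H/(CF3CO)2O cyclization of 3,5-dioxo esters to pyran-2-ones), and because C4 is quaternary the acyloxocarbenium ion can only lose the isopropyl methine proton, which fixes the exocyclic isopropylidene; no stereocentre is formed.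

**Step 4**
Reactants: 9 5,5-dimethyl-6-(propan-2-ylidene)oxane-2,4-dione; 10 isovaleraldehyde (3-methylbutanal); 2 (1R,3Z,5R,9S)-caryophylla-3,8(13)-dien-5-ol
Product: 12 spiro enol lactone cycloadduct (1R,3Z,5R,8S,9S; 4'R), via alkylidene pyrandione 11 (not isolated)
Conditions: ethylenediammonium diacetate (10 mol %), 4 Å molecular sieves, toluene, 23 → 90 °C
Reagents that add atoms: none
Why: In this domino Knoevenagel condensation / inverse-electron-demand hetero-Diels–Alder reaction, the 1-oxadiene of 11 built on the ketone carbonyl (lower LUMO than the lactone carbonyl) should add to the 1,1-disubstituted C8=C13 bond with oxygen going to the more substituted C8, on the outer face of the methylene (Re at C8, the exposed face when the methylene lies on the side of H-9) and with ring methylene C7 endo and the cyclobutane-bearing C9 exo, which sets (8S) and places the isobutyl group of the E-configured heterodiene cis to C7, i.e. (R) at the new CH; the trisubstituted ring alkene is too hindered to compete.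

**Step 5**
Reactants: 12 spiro enol lactone cycloadduct
Product: 13 Tomentodione O
Conditions: hν (254 nm, low-pressure mercury lamp, quartz), degassed MeCN (2 mM), 20 °C, run to partial conversion with recycling of 12
Reagents that add atoms: none
Why: Proposed new method: excitation of the conjugated enol-lactone chromophore (an alkoxyacryloyl group bonded through the ring oxygen to the isopropylidene enol carbon) should cleave the acyl C–O bond homolytically to a tethered acyl / 1-oxoallyl 1,6-biradical, whose recombination at the dimethyl-substituted carbon makes the C(=O)–CMe2 bond; the closest known reaction is the photo-Fries-type 1,3-acyl shift of enol esters to 1,3-diketones. The six-membered carbocycle closes by this intramolecular radical recombination, a formal 1,3-shift from oxygen to carbon that trades the six-membered lactone for the six-membered trione ring. No stereocentre is created, because the new quaternary carbon carries two methyl groups, and the five existing stereocentres and the 3Z alkene lie outside the chromophore. The step needs carbon rather than oxygen recombination and no loss of CO: oxygen recombination only returns 12, which is excited again, the alkenoyl radical decarbonylates slowly, and the two radical ends cannot separate because the dihydropyran carbons hold them together. Neutral light-driven conditions are chosen because the non-enolizable tetramethyl trione is open to retro-Claisen cleavage under the alkoxide conditions of a thermal acyl transfer, and the free C5 hydroxyl would compete there as acyl acceptor.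

**Compound list**

1 | (−)-caryophyllene oxide, (1R,4R,5R,9S)-4,5-epoxycaryophyll-8(13)-ene | C[C@@]12CC[C@@H]3[C@H](CC3(C)C)C(=C)CC[C@H]1O2 | starting material
2 | (1R,3Z,5R,9S)-caryophylla-3,8(13)-dien-5-ol | C/C1=C/C[C@@H]2[C@H](CC2(C)C)C(=C)CC[C@H]1O | intermediate
3 | 2,2,4,4-tetramethylcyclobutane-1,3-dione | CC1(C)C(=O)C(C)(C)C1=O | starting material
4 | tert-butyl acetate | CC(=O)OC(C)(C)C | starting material
5 | lithium enolate of tert-butyl acetate | [Li+].[O-]C(=C)OC(C)(C)C | intermediate
6 | lithium 1-(2-tert-butoxy-2-oxoethyl)-2,2,4,4-tetramethyl-3-oxocyclobutan-1-olate | [Li+].[O-]C1(CC(=O)OC(C)(C)C)C(C)(C)C(=O)C1(C)C | intermediate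
7 | tert-butyl 4,4,6-trimethyl-3,5-dioxoheptanoate | CC(C)C(=O)C(C)(C)C(=O)CC(=O)OC(C)(C)C | intermediate
8 | 4,4,6-trimethyl-3,5-dioxoheptanoic acid | CC(C)C(=O)C(C)(C)C(=O)CC(=O)O | intermediate
9 | 5,5-dimethyl-6-(propan-2-ylidene)oxane-2,4-dione | CC(C)=C1OC(=O)CC(=O)C1(C)C | intermediate
10 | isovaleraldehyde (3-methylbutanal) | CC(C)CC=O | starting material
11 | 5,5-dimethyl-3-(3-methylbutylidene)-6-(propan-2-ylidene)oxane-2,4-dione (alkene geometry not fixed) | CC(C)CC=C1C(=O)OC(=C(C)C)C(C)(C)C1=O | intermediate
12 | (1R,3Z,5R,8S,9S)-caryophyll-3-en-5-ol spiro-joined at C8 to C2 of (4R)-8,8-dimethyl-4-(2-methylpropyl)-7-(propan-2-ylidene)-3,4,7,8-tetrahydro-2H,5H-pyrano[4,3-b]pyran-5-one | C/C1=C/C[C@@H]2[C@H](CC2(C)C)[C@]2(CC[C@H]1O)C[C@@H](CC(C)C)C1=C(O2)C(C)(C)C(=C(C)C)OC1=O | intermediate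
13 | Tomentodione O: (1R,3Z,5R,8S,9S)-caryophyll-3-en-5-ol spiro-joined at C8 to C2 of (4R)-6,6,8,8-tetramethyl-4-(2-methylpropyl)-3,4-dihydro-2H-chromene-5,7(6H,8H)-dione | C/C1=C/C[C@@H]2[C@H](CC2(C)C)[C@]2(CC[C@H]1O)C[C@@H](CC(C)C)C1=C(O2)C(C)(C)C(=O)C(C)(C)C1=O | target

**Step count and risks**

Total steps: 5. Longest linear sequence: 4 (3/4 → 7 → 9 → 12 → 13).

Steps most likely to fail:

Step 5. The acyl/oxoallyl biradical may return mainly by oxygen recombination, so that light only cycles the lactone, or the trione may be consumed by secondary alpha-cleavage and decarbonylation under the same irradiation. The fallback uses known ester and enolate chemistry and sets out from 12. Methanolysis of the enol lactone (NaOMe, MeOH, 0 °C) should give the seco methyl ester with a free isopropyl ketone F1. Treatment of F1 with LiN(SiMe3)2 (3 equiv, one consumed by the hydroxyl) in THF at −78 → −20 °C should close the ring by an intramolecular Claisen (Dieckmann-type) condensation of the only possible ketone enolate onto the ester. A cold quench limits retro-Claisen opening, and the route is rejoined at 13.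

Step 4. The heterodiene may add to the wrong face of the exocyclic methylene of the conformationally mobile (Z)-cyclononenol, and reversible conjugate addition of the free hydroxyl to 11 may drain the heterodiene. The fallback sets out from 1, 9 and 10. The same Knoevenagel/hetero-Diels–Alder domino is run on epoxide 1, which has no hydroxyl and keeps the E-configured nine-membered ring of caryophyllene, to give the epoxide cycloadduct F2. The epoxide of F2 is then opened to the allylic alcohol with Et2AlCl / lithium 2,2,6,6-tetramethylpiperidide as in step 1, and the route is rejoined at 12.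

Step 3. The free beta-keto acid 8 may lose CO2 before the ring closes, or enolization towards the hindered isopropyl group may be too slow under acid. The fallback sets out from 7 and avoids the free acid. Thermolysis of the tert-butyl beta-keto ester (xylene, 140 °C, tert-butanol distilled off) should give the acylketene F3. Its ketene carbon is captured by the 5-keto oxygen, and proton loss from the isopropyl group then gives the enol lactone, so the route is rejoined at 9.

**Further compounds**

F1 | step 5 | methyl (4R)-6-(2,4-dimethyl-3-oxopentan-2-yl)-4-(2-methylpropyl)-3,4-dihydro-2H-pyran-5-carboxylate spiro-joined at C2 to C8 of (1R,3Z,5R,8S,9S)-caryophyll-3-en-5-ol | C/C1=C/C[C@@H]2[C@H](CC2(C)C)[C@]2(CC[C@H]1O)C[C@@H](CC(C)C)C(C(=O)OC)=C(O2)C(C)(C)C(=O)C(C)C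
F2 | step 4 | (4R,5R)-4,5-epoxide analogue of 12 (epoxide cycloadduct with the spiro lactone of 12 at C8 of caryophyllene oxide) | C[C@@]12CC[C@@H]3[C@H](CC3(C)C)[C@]3(CC[C@H]1O2)C[C@@H](CC(C)C)C1=C(O3)C(C)(C)C(=C(C)C)OC1=O
F3 | step 3 | 4,4,6-trimethylhept-1-ene-1,3,5-trione (acylketene) | CC(C)C(=O)C(C)(C)C(=O)C=C=O
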